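## Retrosynthetic overview

1. The target comes from its tetra-MOM ether by one acid step. No skeletal bond is made after the key step.
2. Ring C is opened in one retro-[4+2] cut at O1–C8a and C2–C3. This gives 4-(MOM-oxy)benzaldehyde (C2=O1) and the (Z)-trimethylsilyl enol ether of a 2-fluoroaryl MOM-oxymethyl ketone (C3=C4–C4a=C8a–F), with Me3SiF as the only loss.
3. Enabling feature: in ring C the chain O1–C8a=C4a–C4(=O)–C3 is a vinylogous ester. C8a of ring A lies ortho to the C4 carbonyl but meta to O5 and O7, so a fluorine there is activated by C4=O and not switched off by the ring-A oxygens. C3 is the enolisable carbon next to C4=O.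
4. The fluoroaryl ketone comes from Rubottom alpha-oxygenation of the acetophenone. Its quaternary carbon on C6 comes from aromatic Claisen rearrangement of the 7-O-prenyl ether, steered to C6 by the chelated 5-OH. The starting materials are 5-fluororesorcinol, acetic acid and prenyl bromide.
5. Ring order: rings A and B are bought as arenes. Ring C is the only ring formed, in the key step.

Key step: step 9

Remark: ring atoms carry flavonoid numbering (O1, C2, C3, C4, C4a, C5 to C8, C8a) in the open-chain precursors too.

Assumption: the cinchonidine-derived ammonium salt is taken to favour the (2R,3R) series. If the sense of induction is the opposite, the pseudoenantiomeric cinchonine-derived salt takes its place.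

## Route

Step 1
Reactants: 1 5-fluororesorcinol; 2 acetic acid
Product: 3 1-(2-fluoro-4,6-dihydroxyphenyl)ethan-1-one
Conditions: AcOH, ZnCl2, 140 °C
Reagents that add atoms: none
Why: Nencki-type Friedel–Crafts C-acylation, which should enter para to one hydroxyl and ortho to the other as with resorcinol itself, the carbon between the two hydroxyls being the hindered site.

Step 2
Reactants: 3 1-(2-fluoro-4,6-dihydroxyphenyl)ethan-1-one; 4 prenyl bromide (1-bromo-3-methylbut-2-ene)
Product: 5 1-{2-fluoro-6-hydroxy-4-[(3-methylbut-2-en-1-yl)oxy]phenyl}ethan-1-one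
Conditions: K2CO3 (1.1 equiv), acetone, reflux
Reagents that add atoms: none
Why: Williamson ether synthesis in which only the free para hydroxyl should react, because the ortho hydroxyl is tied up in a hydrogen bond to the acetyl oxygen.

Step 3
Reactants: 5 1-{2-fluoro-6-hydroxy-4-[(3-methylbut-2-en-1-yl)oxy]phenyl}ethan-1-one
Product: 6 1-[6-fluoro-2,4-dihydroxy-3-(2-methylbut-3-en-2-yl)phenyl]ethan-1-one
Conditions: PhNEt2, 185 °C, sealed tube, Ar
Reagents that add atoms: none
Why: Aromatic Claisen rearrangement ([3,3] shift with allyl inversion, then rearomatisation) builds the quaternary benzylic carbon; the chelated 2-hydroxyaryl ketone fixes the ring double bond between the ether carbon and the carbon flanked by both oxygens (as when 4-O-allylresacetophenone gives its 3-allyl isomer), and the acetyl group blocks the para position.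

Step 4
Reactants: 6 1-[6-fluoro-2,4-dihydroxy-3-(2-methylbut-3-en-2-yl)phenyl]ethan-1-one
Product: 7 1-[6-fluoro-2,4-bis(methoxymethoxy)-3-(2-methylbut-3-en-2-yl)phenyl]ethan-1-one
Conditions: NaH, MOMCl, DMF, 0 → 23 °C
Reagents that add atoms: chloromethyl methyl ether, COCCl
Why: Williamson-type O-alkylation of the two sodium phenoxides by the small MOMCl should reach both hindered oxygens and give base- and fluoride-stable protection that one acid step removes.

Step 5
Reactants: 7 1-[6-fluoro-2,4-bis(methoxymethoxy)-3-(2-methylbut-3-en-2-yl)phenyl]ethan-1-one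
Product: 10 1-[6-fluoro-2,4-bis(methoxymethoxy)-3-(2-methylbut-3-en-2-yl)phenyl]-2-hydroxyethan-1-one, via trimethylsilyl enol ether 8 (not isolated), via alpha-silyloxy ketone 9 (not isolated)
Conditions: LiN(SiMe3)2, THF, −78 °C, then Me3SiCl; mCPBA, CH2Cl2, −20 °C; aq. citric acid, THF, 23 °C
Reagents that add atoms: mCPBA, O=C(OO)c1cccc(Cl)c1; chlorotrimethylsilane, C[Si](C)(C)Cl (its silyl group is carried only by 8 and 9)
Why: Rubottom oxidation, in which the electron-rich enol silane should be epoxidised far faster than the monosubstituted, neopentyl-type vinyl group, silyl migration gives the alpha-silyloxy ketone, and mild acid frees the ketol.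

Step 6
Reactants: 10 1-[6-fluoro-2,4-bis(methoxymethoxy)-3-(2-methylbut-3-en-2-yl)phenyl]-2-hydroxyethan-1-one
Product: 11 1-[6-fluoro-2,4-bis(methoxymethoxy)-3-(2-methylbut-3-en-2-yl)phenyl]-2-(methoxymethoxy)ethan-1-one
Conditions: MOMCl, i-Pr2NEt, CH2Cl2, 0 → 23 °C
Reagents that add atoms: chloromethyl methyl ether, COCCl
Why: O-alkylation of the primary ketol under amine base, mild enough that no alkoxide forms to attack the C–F carbon, puts a non-migrating, fluoride-proof group on the future O3.

Step 7
Reactants: 11 1-[6-fluoro-2,4-bis(methoxymethoxy)-3-(2-methylbut-3-en-2-yl)phenyl]-2-(methoxymethoxy)ethan-1-one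
Product: 12 {(Z)-1-[6-fluoro-2,4-bis(methoxymethoxy)-3-(2-methylbut-3-en-2-yl)phenyl]-2-(methoxymethoxy)ethenyl}oxy(trimethyl)silane
Conditions: LiN(SiMe3)2, THF, −78 °C, then Me3SiCl; pentane, filtration under Ar (no aqueous work-up)
Reagents that add atoms: chlorotrimethylsilane, C[Si](C)(C)Cl
Why: Kinetic enolisation and O-silylation, in which lithium chelated between the enolate oxygen and the alpha-alkoxy oxygen should give the Z enol silane, obtained free of salts.

Step 8
Reactants: 13 4-hydroxybenzaldehyde
Product: 14 4-(methoxymethoxy)benzaldehyde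
Conditions: MOMCl, i-Pr2NEt, CH2Cl2, 0 → 23 °C
Reagents that add atoms: chloromethyl methyl ether, COCCl
Why: Standard O-alkylation of the phenol masks the acidic proton that would quench the enolate and blocks quinone methide formation at the future C2.

Step 9
Reactants: 12 {(Z)-1-[6-fluoro-2,4-bis(methoxymethoxy)-3-(2-methylbut-3-en-2-yl)phenyl]-2-(methoxymethoxy)ethenyl}oxy(trimethyl)silane; 14 4-(methoxymethoxy)benzaldehyde
Product: 16 (2R,3R)-3,5,7-tris(methoxymethoxy)-2-[4-(methoxymethoxy)phenyl]-6-(2-methylbut-3-en-2-yl)chroman-4-one, via silyl aldol ether 15 (not isolated)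
Conditions: O-allyl-N-(9-anthracenylmethyl)cinchonidinium hydrogen difluoride (10 mol %), 12 (1.1 equiv), THF–toluene, −40 → 23 °C, slow Ar sweep; pH 7 buffer as soon as 15 is consumed
Reagents that add atoms: none
Why: Proposed new method: fluoride from the catalyst desilylates 12 to the chiral ammonium (Z)-enolate, C3 of which adds to the aldehyde carbon of 14 (C2–C3 bond; the adduct is parked reversibly as silyl ether 15), and the C2 alkoxide then displaces fluoride from C8a by addition–elimination (O1–C8a bond), so every ring closure hands back the fluoride that starts the next cycle and volatile Me3SiF is the only by-product. The closest known reaction types are the cinchona ammonium bifluoride-catalysed Mukaiyama aldol of silyl enol ethers of alpha-alkoxy aryl ketones with aromatic aldehydes, the fluoride-catalysed SNAr of silyl ethers on acyl-activated fluoroarenes, and the domino addition–SNAr annulations of 2-fluoroaryl ketones; their merger into one enantioselective fluoride-relay cycle has not been shown. Ring C closes by a 6-endo-trig addition–elimination on the vinylogous acyl fluoride O=C4–C4a=C8a–F, and the charge of the Meisenheimer adduct rests on O4, C4a, C6 and C8, none of which carries an oxygen donor. Since the aldol addition of a naked enolate is rapidly reversible, both stereocentres are fixed only in this irreversible closure: the half-chair with the C2 aryl and C3 OMOM groups pseudo-equatorial sets the 2,3-trans relation, and the ammonium ion, paired to one face of the flat acylarene anion, leaves the other face of C8a open, which draws the (2R,3R) aldolate out of the equilibrating set. The step needs attack by the oxygen on C2 and not the oxygen on C3 (which would give a benzofuran-3-one), secured by the MOM group on O3 that neither migrates nor falls to fluoride; it needs attack at C8a and not C5, secured by fluoride being the far better nucleofuge and by the tert-alkyl group screening C5; and it needs the absence of achiral cations, secured by the salt-free enol silane. Prompt buffering at the end keeps residual fluoride from opening ring C by E1cB elimination.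

Step 10
Reactants: 16 (2R,3R)-3,5,7-tris(methoxymethoxy)-2-[4-(methoxymethoxy)phenyl]-6-(2-methylbut-3-en-2-yl)chroman-4-one
Product: 17 (2R,3R)-3,5,7-trihydroxy-2-(4-hydroxyphenyl)-6-(2-methylbut-3-en-2-yl)chroman-4-one
Conditions: HCl (2 M in MeOH), MeOH–THF, 40 °C; recrystallisation
Reagents that add atoms: none
Why: Acid-catalysed transacetalisation to methanol frees all four hydroxyls at once; the monosubstituted vinyl group should resist protonation under these mild conditions, and the diequatorial 2,3-trans arrangement, being the thermodynamic one, should hold.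

## Compound list

1 | 5-fluororesorcinol (5-fluorobenzene-1,3-diol) | Oc1cc(O)cc(F)c1 | starting material
2 | acetic acid | CC(=O)O | starting material
3 | 1-(2-fluoro-4,6-dihydroxyphenyl)ethan-1-one | CC(=O)c1c(O)cc(O)cc1F | intermediate
4 | prenyl bromide (1-bromo-3-methylbut-2-ene) | CC(C)=CCBr | starting material
5 | 1-{2-fluoro-6-hydroxy-4-[(3-methylbut-2-en-1-yl)oxy]phenyl}ethan-1-one | CC(=O)c1c(O)cc(OCC=C(C)C)cc1F | intermediate
6 | 1-[6-fluoro-2,4-dihydroxy-3-(2-methylbut-3-en-2-yl)phenyl]ethan-1-one | C=CC(C)(C)c1c(O)cc(F)c(C(C)=O)c1O | intermediate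
7 | 1-[6-fluoro-2,4-bis(methoxymethoxy)-3-(2-methylbut-3-en-2-yl)phenyl]ethan-1-one | C=CC(C)(C)c1c(OCOC)cc(F)c(C(C)=O)c1OCOC | intermediate
8 | {1-[6-fluoro-2,4-bis(methoxymethoxy)-3-(2-methylbut-3-en-2-yl)phenyl]ethenyl}oxy(trimethyl)silane | C=CC(C)(C)c1c(OCOC)cc(F)c(C(=C)O[Si](C)(C)C)c1OCOC | intermediate
9 | 1-[6-fluoro-2,4-bis(methoxymethoxy)-3-(2-methylbut-3-en-2-yl)phenyl]-2-[(trimethylsilyl)oxy]ethan-1-one | C=CC(C)(C)c1c(OCOC)cc(F)c(C(=O)CO[Si](C)(C)C)c1OCOC | intermediate
10 | 1-[6-fluoro-2,4-bis(methoxymethoxy)-3-(2-methylbut-3-en-2-yl)phenyl]-2-hydroxyethan-1-one | C=CC(C)(C)c1c(OCOC)cc(F)c(C(=O)CO)c1OCOC | intermediate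
11 | 1-[6-fluoro-2,4-bis(methoxymethoxy)-3-(2-methylbut-3-en-2-yl)phenyl]-2-(methoxymethoxy)ethan-1-one | C=CC(C)(C)c1c(OCOC)cc(F)c(C(=O)COCOC)c1OCOC | intermediate
12 | {(Z)-1-[6-fluoro-2,4-bis(methoxymethoxy)-3-(2-methylbut-3-en-2-yl)phenyl]-2-(methoxymethoxy)ethenyl}oxy(trimethyl)silane | C=CC(C)(C)c1c(OCOC)cc(F)c(/C(O[Si](C)(C)C)=C/OCOC)c1OCOC | intermediate
13 | 4-hydroxybenzaldehyde | O=Cc1ccc(O)cc1 | starting material
14 | 4-(methoxymethoxy)benzaldehyde | COCOc1ccc(C=O)cc1 | intermediate
15 | (2R,3R)-1-[6-fluoro-2,4-bis(methoxymethoxy)-3-(2-methylbut-3-en-2-yl)phenyl]-2-(methoxymethoxy)-3-[4-(methoxymethoxy)phenyl]-3-[(trimethylsilyl)oxy]propan-1-one | C=CC(C)(C)c1c(OCOC)cc(F)c(c1OCOC)C(=O)[C@H](OCOC)[C@@H](c1ccc(OCOC)cc1)O[Si](C)(C)C | intermediate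
16 | (2R,3R)-3,5,7-tris(methoxymethoxy)-2-[4-(methoxymethoxy)phenyl]-6-(2-methylbut-3-en-2-yl)chroman-4-one | C=CC(C)(C)c1c(OCOC)cc2c(c1OCOC)C(=O)[C@H](OCOC)[C@@H](c1ccc(OCOC)cc1)O2 | intermediate
17 | (2R,3R)-3,5,7-trihydroxy-2-(4-hydroxyphenyl)-6-(2-methylbut-3-en-2-yl)chroman-4-one (6-(1,1-dimethylallyl)aromadendrin) | C=CC(C)(C)c1c(O)cc2c(c1O)C(=O)[C@H](O)[C@@H](c1ccc(O)cc1)O2 | target

## Step count and risks

Total step count: 10. Longest linear sequence: 9 (steps 1 to 7, 9 and 10).

**Step 9.**
- What may go wrong: facial selectivity in the ring closure may be poor. The reaction may stall at the desilylated ketone because the aldol pre-equilibrium lies far to the left. Residual fluoride may open ring C.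
- Fallback: it uses known reaction types only, sets out from 7 and comes back at 17. Condensation of 7 with N,N-dimethylformamide dimethyl acetal in hot toluene should give the enaminone F1. K3PO4 in wet DMSO exchanges the amine for oxygen and closes, by SNAr of the enolate oxygen on the C–F carbon, the chromone F2. Asymmetric conjugate addition of 4-(methoxymethoxy)phenylboronic acid follows, under divalent palladium as Pd(OCOCF3)2 with an enantiopure 4-tert-butyl-2-(2-pyridyl)oxazoline ligand (the enantiomer that serves the 2S series). It should give the (2S)-flavanone F3. LiN(SiMe3)2 with Me3SiCl present at −78 °C gives the enol silane F4. Its Rubottom oxidation, anti to the C2 aryl group, gives the trans-3-hydroxyflavanone F5. The conditions of step 10 then give 17.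

**Step 3.**
- What may go wrong: the allyl unit may migrate to the other free ortho carbon, next to C–F. The product phenol may also add thermally to its own vinyl group.
- Fallback: it sets out from 3 and comes back at 7. The free para hydroxyl is capped first (MOMCl, i-Pr2NEt) to give the mono-MOM ether F6. The chelated hydroxyl is then prenylated with 3-methylbut-2-en-1-ol under Mitsunobu conditions to give the ortho prenyl ether F7, whose only free ortho carbon is the wanted one. Claisen rearrangement under Eu(fod)3 (10 mol %, CHCl3, 60 °C) relies on trivalent europium chelated by the ketone and ether oxygens. The temperature is low enough that rearomatisation should outrun a further Cope shift, which gives the phenol F8. NaH and MOMCl then give 7.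

**Step 5.**
- What may go wrong: the peracid may attack the vinyl group or the electron-rich ring. The enol silane may hydrolyse back to the ketone.
- Fallback: it sets out from 7 and comes back at 10. LiN(SiMe3)2 and then 2,2,2-trifluoroethyl trifluoroacetate give the trifluoroacetyl ketone F9. Methanesulfonyl azide, Et3N and water transfer the diazo group with loss of the trifluoroacetyl group to give the diazoketone F10. Rh2(OAc)4 in wet THF inserts the carbene into an O–H bond of water to give 10.

## Further compounds

F1 | step 9 | (E)-3-(dimethylamino)-1-[6-fluoro-2,4-bis(methoxymethoxy)-3-(2-methylbut-3-en-2-yl)phenyl]prop-2-en-1-one | C=CC(C)(C)c1c(OCOC)cc(F)c(C(=O)/C=C/N(C)C)c1OCOC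
F2 | step 9 | 5,7-bis(methoxymethoxy)-6-(2-methylbut-3-en-2-yl)-4H-chromen-4-one | C=CC(C)(C)c1c(OCOC)cc2occc(=O)c2c1OCOC
F3 | step 9 | (2S)-5,7-bis(methoxymethoxy)-2-[4-(methoxymethoxy)phenyl]-6-(2-methylbut-3-en-2-yl)chroman-4-one | C=CC(C)(C)c1c(OCOC)cc2c(c1OCOC)C(=O)C[C@@H](c1ccc(OCOC)cc1)O2
F4 | step 9 | {(2S)-5,7-bis(methoxymethoxy)-2-[4-(methoxymethoxy)phenyl]-6-(2-methylbut-3-en-2-yl)-2H-chromen-4-yl}oxy(trimethyl)silane | C=CC(C)(C)c1c(OCOC)cc2c(c1OCOC)C(O[Si](C)(C)C)=C[C@@H](c1ccc(OCOC)cc1)O2
F5 | step 9 | (2R,3R)-3-hydroxy-5,7-bis(methoxymethoxy)-2-[4-(methoxymethoxy)phenyl]-6-(2-methylbut-3-en-2-yl)chroman-4-one | C=CC(C)(C)c1c(OCOC)cc2c(c1OCOC)C(=O)[C@H](O)[C@@H](c1ccc(OCOC)cc1)O2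
F6 | step 3 | 1-[2-fluoro-6-hydroxy-4-(methoxymethoxy)phenyl]ethan-1-one | CC(=O)c1c(O)cc(OCOC)cc1F
F7 | step 3 | 1-{2-fluoro-4-(methoxymethoxy)-6-[(3-methylbut-2-en-1-yl)oxy]phenyl}ethan-1-one | CC(=O)c1c(OCC=C(C)C)cc(OCOC)cc1F
F8 | step 3 | 1-[6-fluoro-2-hydroxy-4-(methoxymethoxy)-3-(2-methylbut-3-en-2-yl)phenyl]ethan-1-one | C=CC(C)(C)c1c(OCOC)cc(F)c(C(C)=O)c1O
F9 | step 5 | 4,4,4-trifluoro-1-[6-fluoro-2,4-bis(methoxymethoxy)-3-(2-methylbut-3-en-2-yl)phenyl]butane-1,3-dione | C=CC(C)(C)c1c(OCOC)cc(F)c(C(=O)CC(=O)C(F)(F)F)c1OCOC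
F10 | step 5 | 2-diazo-1-[6-fluoro-2,4-bis(methoxymethoxy)-3-(2-methylbut-3-en-2-yl)phenyl]ethan-1-one | C=CC(C)(C)c1c(OCOC)cc(F)c(C(=O)C=[N+]=[N-])c1OCOC
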